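**Plan**

- Retrosynthetic cuts, in order: the ester C(=O)–O3 bond and the five O–benzyl bonds; the C2–H bond together with the two C–O bonds of an oxirane fused across C2–C3; the C2–aryl bond to ring B; finally C4–C4a and O1–C2, which release phloroglucinol and acrylic acid.
- Forward order: ring C is annulated onto ring A as a lactone, ring B is joined at C2 by cross-coupling of the lactone-derived enol phosphate, the oxirane is fused onto the resulting 4H-chromene and opened by hydride, and the 4-hydroxybenzoyl group is attached last.
- Enabling feature: in ring C the array O1–C2(aryl)–C3(O)–C4H2 is an aryl-substituted cyclic enol ether plus one oxygen atom and one hydride, the pattern of a 2-hydroxy C-aryl glycoside.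
- Stereochemistry: C3 (R) comes from catalyst-controlled, face-selective oxygen transfer by a D-fructose-derived chiral dioxirane; C2 (R) comes from hydride entering C2 with inversion, which leaves the aryl group cis to the C3 oxygen.

Key step: step 5

Assumption: the oxirane made in step 5 tolerates a cold, base-buffered extraction and is reduced at once as a dried solution; it is never chromatographed or stored.

**Step 1**
Reactants: 1 phloroglucinol; 2 acrylic acid
Product: 4 5,7-dihydroxychroman-2-one, via 3-(2,4,6-trihydroxyphenyl)propanoic acid 3 (not isolated)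
Conditions: Amberlyst-15, toluene, reflux, Dean–Stark; 1 in excess
Reagents that add atoms: none
Why: Acid-catalysed Friedel–Crafts conjugate addition (hydroarylation) of the very electron-rich arene to acrylic acid gives the arylpropanoic acid, which lactonises onto an ortho hydroxyl as water is removed; the threefold symmetry of 1 allows one regioisomer only, and the excess of 1 holds back a second annulation.

**Step 2**
Reactants: 4 5,7-dihydroxychroman-2-one
Product: 5 5,7-bis(benzyloxy)chroman-2-one
Conditions: BnBr, anhydrous K2CO3, acetone, reflux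
Reagents that add atoms: benzyl bromide, BrCc1ccccc1
Why: Williamson ether synthesis on the two phenols; with anhydrous K2CO3 in acetone no external nucleophile is present to open the aryl lactone.

**Step 3**
Reactants: 5 5,7-bis(benzyloxy)chroman-2-one
Product: 6 5,7-bis(benzyloxy)-4H-chromen-2-yl diphenyl phosphate
Conditions: KN(SiMe3)2 added to 5 + (PhO)2P(O)Cl, THF–DMPU, −78 °C; filtration through Et3N-deactivated silica
Reagents that add atoms: diphenyl chlorophosphate, O=P(Cl)(Oc1ccccc1)Oc1ccccc1
Why: Ketene acetal phosphate formation by O-phosphorylation of the deprotonated lactone, the usual entry to lactone-derived cross-coupling partners; with the chlorophosphate already present at −78 °C the anion is trapped before it can expel the phenoxide or undergo Claisen condensation.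

**Step 4**
Reactants: 6 5,7-bis(benzyloxy)-4H-chromen-2-yl diphenyl phosphate; 7 [3,4-bis(benzyloxy)phenyl]boronic acid
Product: 8 5,7-bis(benzyloxy)-2-[3,4-bis(benzyloxy)phenyl]-4H-chromene
Conditions: Pd(PPh3)4 (5 mol %), aq. Na2CO3, DME, 70 °C, degassed; basic alumina, under argon
Reagents that add atoms: none
Why: Suzuki–Miyaura coupling of a ketene acetal phosphate, in which zerovalent palladium inserts into the C2–O(P) bond, the aryl group is transferred from the boronate and reductive elimination forms the C2–aryl bond; the benzyl ethers and the new enol ether are stable to the basic medium.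

**Step 5**
Reactants: 8 5,7-bis(benzyloxy)-2-[3,4-bis(benzyloxy)phenyl]-4H-chromene
Product: 9 (2S,3R)-5,7-bis(benzyloxy)-2-[3,4-bis(benzyloxy)phenyl]-2,3-epoxychroman
Conditions: Shi ketone (1,2:4,5-di-O-isopropylidene-β-D-erythro-2,3-hexodiulo-2,6-pyranose, from D-fructose, 0.3 equiv), Oxone (2KHSO5·KHSO4·K2SO4), K2CO3, Bu4NHSO4, MeCN–CH2(OMe)2–aq. Na2B4O7/Na2EDTA buffer (pH 10.5), −10 °C; cold extraction into Et2O (trace Et3N), dried over K2CO3, used at once
Reagents that add atoms: potassium peroxymonosulfate (active salt of Oxone), [K+].[O-]S(=O)(=O)OO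
Why: Peroxymonosulfate converts the chiral ketone into its dioxirane, which hands one oxygen atom to the electron-rich C2=C3 enol ether in a single concerted, asynchronous step through a spiro transition state and so regenerates the ketone. The closest known reaction type is the Shi epoxidation of trisubstituted aryl alkenes, enol ethers and enol esters; the carbocyclic analogue 1-phenylcyclohexene is known to receive oxygen from this ketone on the face that corresponds to the (2S,3R) oxide here. The oxirane ring closes by suprafacial [2+1] oxygen-atom transfer, so the lasting O–C3 bond and the temporary O–C2 bond form on the same face and the three-membered ring is necessarily cis-fused to ring C. C3 (R) is fixed by the catalyst, whose spiro arrangement turns the only olefinic hydrogen, C3–H, toward the fused dioxolane of the ketone, and C2 (S) follows from the syn addition. The step needs chemoselectivity for the enol ether, which is the only alkene and far more nucleophilic than the alkoxyarenes and benzylic C–H bonds, and it needs the acid-labile oxirane to survive, which the pH 10.5 buffer, the low temperature and the two-phase medium are meant to secure.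

**Step 6**
Reactants: 9 (2S,3R)-5,7-bis(benzyloxy)-2-[3,4-bis(benzyloxy)phenyl]-2,3-epoxychroman
Product: 10 (2R,3R)-5,7-bis(benzyloxy)-2-[3,4-bis(benzyloxy)phenyl]chroman-3-ol (5,7,3',4'-tetra-O-benzyl-(−)-epicatechin)
Conditions: LiBHEt3 (Super-Hydride), THF, −78 → −20 °C; then H2O
Reagents that add atoms: none
Why: Reductive opening of an epoxy ether by a strongly nucleophilic, non-Lewis-acidic borohydride, the reaction type used to reduce 1,2-anhydro sugars at the anomeric carbon: hydride should attack C2, whose C–O bond is weakened by O1 and the electron-rich aryl ring, from the side opposite the departing oxygen, so that H ends trans and the aryl group cis to the untouched C3 oxygen, which fixes C2 as R.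

**Step 7**
Reactants: 10 5,7,3',4'-tetra-O-benzyl-(−)-epicatechin; 11 4-(benzyloxy)benzoic acid
Product: 12 (2R,3R)-5,7-bis(benzyloxy)-2-[3,4-bis(benzyloxy)phenyl]chroman-3-yl 4-(benzyloxy)benzoate
Conditions: DCC, DMAP, CH2Cl2, 0 °C → rt
Reagents that add atoms: none
Why: Steglich esterification, in which carbodiimide activation and acyl transfer by DMAP acylate the hindered axial C3 hydroxyl on oxygen only, so the configuration at C2 and C3 is retained.

**Step 8**
Reactants: 12 (2R,3R)-5,7-bis(benzyloxy)-2-[3,4-bis(benzyloxy)phenyl]chroman-3-yl 4-(benzyloxy)benzoate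
Product: 13 epicatechin 3-O-p-hydroxybenzoate
Conditions: H2 (1 atm), Pd(OH)2/C, THF–MeOH, rt
Reagents that add atoms: none
Why: Catalytic hydrogenolysis of the five aryl benzyl ethers under neutral conditions, which should leave the ester and the cyclic benzylic C2–O1 ether intact and avoids base that could epimerise C2 of the free phenol.

**Compound list**

1 | phloroglucinol | Oc1cc(O)cc(O)c1 | starting material
2 | acrylic acid | C=CC(=O)O | starting material
3 | 3-(2,4,6-trihydroxyphenyl)propanoic acid | OC(=O)CCc1c(O)cc(O)cc1O | intermediate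
4 | 5,7-dihydroxychroman-2-one | O=C1CCc2c(O)cc(O)cc2O1 | intermediate
5 | 5,7-bis(benzyloxy)chroman-2-one | O=C1CCc2c(OCc3ccccc3)cc(OCc3ccccc3)cc2O1 | intermediate
6 | 5,7-bis(benzyloxy)-4H-chromen-2-yl diphenyl phosphate | O=P(Oc1ccccc1)(Oc1ccccc1)OC1=CCc2c(OCc3ccccc3)cc(OCc3ccccc3)cc2O1 | intermediate
7 | [3,4-bis(benzyloxy)phenyl]boronic acid | OB(O)c1ccc(OCc2ccccc2)c(OCc2ccccc2)c1 | starting material
8 | 5,7-bis(benzyloxy)-2-[3,4-bis(benzyloxy)phenyl]-4H-chromene | C1=C(c2ccc(OCc3ccccc3)c(OCc3ccccc3)c2)Oc2cc(OCc3ccccc3)cc(OCc3ccccc3)c2C1 | intermediate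
9 | (2S,3R)-5,7-bis(benzyloxy)-2-[3,4-bis(benzyloxy)phenyl]-2,3-epoxychroman | O1[C@@H]2Cc3c(OCc4ccccc4)cc(OCc4ccccc4)cc3O[C@]12c1ccc(OCc2ccccc2)c(OCc2ccccc2)c1 | intermediate
10 | (2R,3R)-5,7-bis(benzyloxy)-2-[3,4-bis(benzyloxy)phenyl]chroman-3-ol | O[C@@H]1Cc2c(OCc3ccccc3)cc(OCc3ccccc3)cc2O[C@@H]1c1ccc(OCc2ccccc2)c(OCc2ccccc2)c1 | intermediate
11 | 4-(benzyloxy)benzoic acid | O=C(O)c1ccc(OCc2ccccc2)cc1 | starting material
12 | (2R,3R)-5,7-bis(benzyloxy)-2-[3,4-bis(benzyloxy)phenyl]chroman-3-yl 4-(benzyloxy)benzoate | O=C(O[C@@H]1Cc2c(OCc3ccccc3)cc(OCc3ccccc3)cc2O[C@@H]1c1ccc(OCc2ccccc2)c(OCc2ccccc2)c1)c1ccc(OCc2ccccc2)cc1 | intermediate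
13 | (2R,3R)-2-(3,4-dihydroxyphenyl)-5,7-dihydroxychroman-3-yl 4-hydroxybenzoate (epicatechin 3-O-p-hydroxybenzoate) | O=C(O[C@@H]1Cc2c(O)cc(O)cc2O[C@@H]1c1ccc(O)c(O)c1)c1ccc(O)cc1 | target

**Step count**

Total: 8 steps. Longest linear sequence: 8 steps (1 and 2 to 13; 7 and 11 are purchased).

**Steps most likely to fail**

1. Step 6. The oxirane may ionise to the C2 oxocarbenium ion before hydride arrives, so that hydride is delivered from the alkoxide face or without facial control and the cis relation is lost. Hydride may also attack C3, after which the hemiketal collapses to an open-chain ketone that is reduced further. The fallback sets out from 9 and comes back at 10. The oxirane is treated with a mild Lewis acid (catalytic ZnCl2 or MgBr2·OEt2, toluene, −40 °C) to trigger a Meinwald-type 1,2-hydride shift from C3 to C2. Because the shift is suprafacial, the hydrogen must arrive at C2 on the face opposite the former C3–O bond however far C2–O cleavage has advanced, which should give (2R)-5,7-bis(benzyloxy)-2-[3,4-bis(benzyloxy)phenyl]chroman-3-one F1. Reduction with LiBH(s-Bu)3 (L-Selectride) in THF at −78 °C, from the face away from the C2 aryl group, should then give the cis alcohol 10. In this variant the chirality set at C3 in the key step is relayed to C2, and C3 is re-created under substrate control.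

2. Step 5. The oxirane may be opened by solvolysis in the aqueous buffer before it can be extracted, or enantioface selection may be eroded by direct, uncatalysed oxygen transfer from peroxymonosulfate to the very electron-rich enol ether. The fallback sets out from 8 and comes back at 10. Epoxidation with a dried acetone solution of dimethyldioxirane in CH2Cl2 at −40 °C, followed only by removal of the volatiles, should give racemic (2S*,3R*)-5,7-bis(benzyloxy)-2-[3,4-bis(benzyloxy)phenyl]-2,3-epoxychroman F2 without any contact with water. Reduction with LiBHEt3 as in step 6 should give racemic cis-5,7-bis(benzyloxy)-2-[3,4-bis(benzyloxy)phenyl]chroman-3-ol F3. The enantiomers are then separated by preparative chromatography on a chiral stationary phase, and the (2R,3R) enantiomer is 10. Asymmetric catalysis is given up for a resolution here.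

3. Step 3. The deprotonated aryl lactone may fragment to a ketene and a phenoxide, condense with itself (Claisen), or the ketene acetal phosphate may hydrolyse on handling. The fallback sets out from 5 and comes back at 8, replacing steps 3 and 4. The lactone is opened with MeNHOMe·HCl/AlMe3 (CH2Cl2, 0 °C) to 3-[2,4-bis(benzyloxy)-6-hydroxyphenyl]-N-methoxy-N-methylpropanamide F4. After deprotonation of the phenol with i-PrMgCl, [3,4-bis(benzyloxy)phenyl]magnesium bromide F5 (from 4-bromo-1,2-bis(benzyloxy)benzene and Mg in THF) is added. This should give 3-[2,4-bis(benzyloxy)-6-hydroxyphenyl]-1-[3,4-bis(benzyloxy)phenyl]propan-1-one F6, which is in equilibrium with its cyclic hemiketal. Cyclodehydration with catalytic TsOH in toluene over 4 Å molecular sieves should give the 4H-chromene 8.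

**Further compounds**

F1 | step 6 | (2R)-5,7-bis(benzyloxy)-2-[3,4-bis(benzyloxy)phenyl]chroman-3-one | O=C1Cc2c(OCc3ccccc3)cc(OCc3ccccc3)cc2O[C@@H]1c1ccc(OCc2ccccc2)c(OCc2ccccc2)c1
F2 | step 5 | racemic (2S*,3R*)-5,7-bis(benzyloxy)-2-[3,4-bis(benzyloxy)phenyl]-2,3-epoxychroman | O1[C@@H]2Cc3c(OCc4ccccc4)cc(OCc4ccccc4)cc3O[C@]12c1ccc(OCc2ccccc2)c(OCc2ccccc2)c1.O1[C@H]2Cc3c(OCc4ccccc4)cc(OCc4ccccc4)cc3O[C@@]12c1ccc(OCc2ccccc2)c(OCc2ccccc2)c1
F3 | step 5 | racemic cis-5,7-bis(benzyloxy)-2-[3,4-bis(benzyloxy)phenyl]chroman-3-ol | O[C@@H]1Cc2c(OCc3ccccc3)cc(OCc3ccccc3)cc2O[C@@H]1c1ccc(OCc2ccccc2)c(OCc2ccccc2)c1.O[C@H]1Cc2c(OCc3ccccc3)cc(OCc3ccccc3)cc2O[C@H]1c1ccc(OCc2ccccc2)c(OCc2ccccc2)c1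
F4 | step 3 | 3-[2,4-bis(benzyloxy)-6-hydroxyphenyl]-N-methoxy-N-methylpropanamide | CON(C)C(=O)CCc1c(O)cc(OCc2ccccc2)cc1OCc1ccccc1
F5 | step 3 | [3,4-bis(benzyloxy)phenyl]magnesium bromide | Br[Mg]c1ccc(OCc2ccccc2)c(OCc2ccccc2)c1
F6 | step 3 | 3-[2,4-bis(benzyloxy)-6-hydroxyphenyl]-1-[3,4-bis(benzyloxy)phenyl]propan-1-one | O=C(CCc1c(O)cc(OCc2ccccc2)cc1OCc1ccccc1)c1ccc(OCc2ccccc2)c(OCc2ccccc2)c1
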